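The numbers in the tables were generated by integration for an exercise, and the scatter is random.

Which of starting material, target and over-reaction product stands highest at the end of violet and of ochre, and at how much?

| flask | starting material | partner | second substrate | third substrate | remark | time |
|---|---|---|---|---|---|---|
| dawn | 0.10 M | 0.15 M | 0.10 M | 0.20 M | run made earlier |  |
| noon | 0.10 M | 0.40 M | 0.10 M | 0.20 M | run made earlier |  |
| violet | 0.10 M | 0.540 M | 0.100 M | 0.200 M |  | 25 min |
| ochre | 0.10 M | 0.180 M | 0.100 M | 0.200 M |  | 25 min |

| run | time / min | starting material / % | target / % | over-reaction product / % |
|---|---|---|---|---|
| dawn | 2.00 | 93.0 | 4.2 | 0 |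
| dawn | 4.00 | 92.8 | 9.6 | 0.5 |
| dawn | 6.00 | 89.5 | 10.8 | 1.3 |
| dawn | 8.00 | 85.8 | 15.0 | 0 |
| dawn | 10.0 | 87.4 | 13.6 | 1.7 |
| dawn | 12.0 | 83.9 | 13.9 | 0.7 |
| noon | 1.00 | 91.1 | 8.9 | 1.2 |
| noon | 1.50 | 86.2 | 11.7 | 0 |
| noon | 3.00 | 79.8 | 18.6 | 0.9 |
| noon | 5.00 | 74.2 | 26.7 | 1.6 |
| noon | 8.00 | 60.9 | 35.7 | 3.3 |
| noon | 12.0 | 54.2 | 40.9 | 6.0 |

(standard deviation of a reading: 1 percentage point)

- which of these there is most of at the end, counted by the starting material in it, violet (target / starting material / over-reaction product)
- which of these there is most of at the end, counted by the starting material in it, ochre (target / starting material / over-reaction product)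
- how much there is at the end of the one of these that leads, in percent of the starting material charged: violet
- how much there is at the end of the one of these that leads, in percent of the starting material charged: ochre

- amounts and yields of target count idle adduct too
- the analysis behind the earlier runs scatters by 1 percentage point, standard deviation
- candidate steps: starting material + partner -> target; second substrate + partner -> second product; third substrate + partner -> third product; third substrate + target <-> idle adduct; target -> over-reaction product

Follow one molecule of partner: if it reacts, it ends on one of the three substrates, and each substrate molecule takes one. So the recipe table gives a count, the spare partner S = c(partner) − c(starting material) − c(second substrate) − c(third substrate), taken from the charges, which in violet is 0.140 M.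

Reading the other rows, dawn has −0.250 M, so partner is the limiting reagent there, and its starting material goes from 85.8% at 8.00 min to 83.9% at 12.0 min. We take this flattening as the partner being used up. On that reading, with its scatter, a partner molecule in dawn had a chance of 10.7% of landing on starting material.

Ochre has the same substrates and S = −0.220 M, so with the same chance we reckon 80.7% of its starting material remains, and that leads.

Noon's 0.40 M of partner just equals the sum of its substrates, so S is zero there. Its first reading, with its scatter, gives a rate constant of about 0.233 M⁻¹ min⁻¹ for starting material with partner, and its last shows 6.0% of over-reaction product beside 40.9% of target.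

In violet, we expect partner to stay above S, so even at that floor we reckon starting material falls to about 44.2% or lower, and we expect target to lead.

The forecast puts target ahead in violet at 55% and starting material ahead in ochre at 79%, where, it says, “the reaction stalls”.

The flasks give target at 58.9% in violet and starting material at 75.3% in ochre.

    starting material + partner → target (k = 0.00390 M⁻¹ s⁻¹)
    second substrate + partner → second product (k = 0.0289 M⁻¹ s⁻¹)
    third substrate + partner → third product (k = 0.00456 M⁻¹ s⁻¹)
    third substrate + target ⇌ idle adduct, settled at all times (K = 2.90 M⁻¹)
    target → over-reaction product (k = 3.48 × 10⁻⁴ s⁻¹)

The difference in partner is the main reason for the gap in target between violet and ochre: violet's 58.9% of target falls to 19.1% when it is charged with ochre's partner. Violet ends with 0.197 M of partner, its spare 0.140 M plus what the substrates have not yet taken. Our 80.7% for ochre lies above the 75.3% it ends at: ochre's starting material already stood at 80.0% at 12.5 min, with 18.8% of its partner still there, so a flattening need not mean that partner is used up.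

Ochre charged with 0.45 M of partner has S = 0.0500 M, positive, so we expect partner to outlast the substrates and target to lead. That flask gives target at 52.7%, with 29.8% of its partner left.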